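## Retrosynthetic overview

1. Target 13 ⇐ acetonide 12 by acetal hydrolysis.
2. 12 ⇐ enone 6 + the β-oxido C17 organometallic from epoxide 9 (C1–C1' bond); 1,2-addition anti to the dioxolane sets C1.
3. 6 ⇐ meso diene acetonide 3 by enantiotopos-selective hydroboration (the symmetry-breaking step), then oxidation.
4. 3 ⇐ benzene by enzymatic cis-dihydroxylation (the dearomatising step) and acetonide formation; 9 ⇐ (Z)-hexadec-9-enal by methylenation and hydrolytic kinetic resolution.
5. Rings: the carbocycle is the benzene ring itself and is never constructed; only the temporary dioxolane (step 2) and the oxirane (step 5) are formed.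

Assumptions: (Z)-hexadec-9-enal (pheromone grade) and crystalline (−)-Ipc2BH are taken as purchasable/in stock; the whole-cell oxidation counts as one step; the target is read as (1R,4R,5S,2'S,10'Z), with the three ring hydroxyls mutually cis.

## Route

Step 1
Reactants: 1 benzene
Product: 2 cis-cyclohexa-3,5-diene-1,2-diol (meso, 1R,2S)
Conditions: E. coli JM109(pDTG601) whole cells (toluene dioxygenase, IPTG), glucose feed, benzene via vapour phase, air, pH 7 phosphate, 30 °C; EtOAc extraction
Reagents that add atoms: dioxygen, O=O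
Why: Rieske arene dioxygenase cis-dihydroxylation delivers both atoms of one O2 to the same face of one C=C, giving the meso cis-diol, and the strain lacks the diol dehydrogenase that would rearomatise it to catechol.

Step 2
Reactants: 2 cis-cyclohexa-3,5-diene-1,2-diol
Product: 3 (3aR,7aS)-2,2-dimethyl-3a,7a-dihydro-1,3-benzodioxole (meso diene acetonide)
Conditions: 2,2-dimethoxypropane, TsOH·H2O (1 mol %), acetone, 0 °C, 20 min; Et3N quench; used at once (dimerises on standing)
Reagents that add atoms: 2,2-dimethoxypropane, COC(C)(C)OC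
Why: Acid-catalysed transketalisation (acetonide formation) outruns dehydration to phenol at 0 °C and gives a cis-fused dioxolane that shields one face of the diene, with no stereocentre changed.

Step 3
Reactants: 3 meso diene acetonide
Product: 5 (1S,4R,5S)-4,5-(isopropylidenedioxy)cyclohex-2-en-1-ol (OH trans to the dioxolane), via allylborane 4 (not isolated)
Conditions: (−)-Ipc2BH (from (+)-α-pinene, 1.0 equiv), THF, −25 °C, 24 h; then 3 M NaOH, 30% H2O2, 0 °C → rt
Reagents that add atoms: (−)-diisopinocampheylborane, B([C@@H]1C[C@@H]2C[C@H]([C@H]1C)C2(C)C)[C@@H]1C[C@@H]2C[C@H]([C@H]1C)C2(C)C (boron and Ipc groups of 4 only); hydrogen peroxide, OO (oxygen of 5)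
Why: Proposed new method: Brown asymmetric hydroboration–oxidation used as an enantiotopos-selective desymmetrisation, the closest known reaction being Ipc2BH hydroboration of cyclohexa-1,3-diene (boron on an internal carbon, allylborane, cyclohex-2-enol in high ee after oxidation); here the reagent must come anti to the dioxolane, the terminal diene carbons are the more hindered ones, and by the cis-alkene rule the (−)-reagent picks the internal carbon that becomes the 1S carbinol on oxidation with retention (the (+)-reagent is used if the sense proves opposite).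

Step 4
Reactants: 5 (1S,4R,5S)-4,5-(isopropylidenedioxy)cyclohex-2-en-1-ol
Product: 6 (4R,5S)-4,5-(isopropylidenedioxy)cyclohex-2-en-1-one
Conditions: activated MnO2 (15 equiv), CH2Cl2, rt
Reagents that add atoms: none
Why: Neutral MnO2 allylic alcohol oxidation removes only the carbinol stereocentre and avoids base-induced β-elimination of the C5 oxygen, leaving C4 and C5 intact.

Step 5
Reactants: 7 (Z)-hexadec-9-enal
Product: 8 rac-2-[(8Z)-pentadec-8-en-1-yl]oxirane
Conditions: Me3S+ I− (1.3 equiv), n-BuLi (1.25 equiv), THF, −10 °C; then 7, −10 °C → rt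
Reagents that add atoms: trimethylsulfonium iodide, C[S+](C)C.[I-]
Why: Corey–Chaykovsky methylenation, in which the sulfonium ylide adds to the aldehyde and the betaine closes to the terminal epoxide while the isolated Z-alkene is inert.

Step 6
Reactants: 8 rac-2-[(8Z)-pentadec-8-en-1-yl]oxirane
Product: 9 (S)-2-[(8Z)-pentadec-8-en-1-yl]oxirane
Conditions: (S,S)-(salen)Co(III)OAc (1 mol %), H2O (0.55 equiv), minimal THF, 0 °C → rt, 20 h; chromatography
Reagents that add atoms: none
Why: Jacobsen hydrolytic kinetic resolution, in which this catalyst enantiomer hydrates the (R)-epoxide much faster and leaves (S)-9 in >99% ee, which fixes C2' of the target.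

Step 7
Reactants: 9 (S)-2-[(8Z)-pentadec-8-en-1-yl]oxirane; 6 (4R,5S)-4,5-(isopropylidenedioxy)cyclohex-2-en-1-one
Product: 12 (1R,4R,5S)-1-[(2S,10Z)-2-hydroxyheptadec-10-en-1-yl]-4,5-(isopropylidenedioxy)cyclohex-2-en-1-ol, via dilithio alkoxide 10 (not isolated), via organocerium 11 (not isolated)
Conditions: 9 (1.3 equiv), LiDBB (2.6 equiv, from Li and DBB), THF, −78 °C, 15 min; dry CeCl3 (1.4 equiv), −78 °C, 45 min; 6 (1.0 equiv), −78 °C, 1 h; aq NH4Cl
Reagents that add atoms: lithium 4,4'-di-tert-butylbiphenylide, [Li+].CC(C)(C)c1ccc(cc1)[C]1C=C[C-](C=C1)C(C)(C)C (lithium of 10); cerium(III) chloride, Cl[Ce](Cl)Cl (Ce and Cl of 11)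
Why: Reductive lithiation of the terminal epoxide cleaves the less substituted C–O bond to a primary β-lithioalkoxide without touching C2', and after transmetalation the less basic organocerium adds 1,2 to the enone from the convex face anti to the cis-fused dioxolane, so the new tertiary OH is cis to the C4/C5 oxygens (C1 = R).

Step 8
Reactants: 12 acetonide-protected adduct
Product: 13 (1R,4R,5S)-1-[(2S,10Z)-2-hydroxyheptadec-10-en-1-yl]cyclohex-2-ene-1,4,5-triol (target)
Conditions: AcOH/H2O 4:1, rt → 35 °C; toluene azeotrope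
Reagents that add atoms: none
Why: Mild acid-catalysed acetal hydrolysis frees the cis-diol without touching a stereocentre, and the tertiary allylic alcohol should not ionise because its allyl cation is destabilised by the adjacent C4–O bond.

## Compound list

1 | benzene | c1ccccc1 | starting material
2 | cis-cyclohexa-3,5-diene-1,2-diol (meso) | C1=C[C@@H](O)[C@@H](O)C=C1 | intermediate
3 | (3aR,7aS)-2,2-dimethyl-3a,7a-dihydro-1,3-benzodioxole (meso) | C1=C[C@H]2OC(C)(C)O[C@H]2C=C1 | intermediate
4 | [(1S,4R,5S)-4,5-(isopropylidenedioxy)cyclohex-2-en-1-yl]diisopinocampheylborane (not isolated) | B([C@@H]1C=C[C@H]2OC(C)(C)O[C@H]2C1)([C@@H]1C[C@@H]2C[C@H]([C@H]1C)C2(C)C)[C@@H]1C[C@@H]2C[C@H]([C@H]1C)C2(C)C | intermediate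
5 | (1S,4R,5S)-4,5-(isopropylidenedioxy)cyclohex-2-en-1-ol | O[C@@H]1C=C[C@H]2OC(C)(C)O[C@H]2C1 | intermediate
6 | (4R,5S)-4,5-(isopropylidenedioxy)cyclohex-2-en-1-one | O=C1C=C[C@H]2OC(C)(C)O[C@H]2C1 | intermediate
7 | (Z)-hexadec-9-enal | CCCCCC/C=C\CCCCCCCC=O | starting material
8 | rac-2-[(8Z)-pentadec-8-en-1-yl]oxirane | CCCCCC/C=C\CCCCCCCC1CO1 | intermediate
9 | (S)-2-[(8Z)-pentadec-8-en-1-yl]oxirane | CCCCCC/C=C\CCCCCCC[C@H]1CO1 | intermediate
10 | dilithium (2R,10Z)-1-lithioheptadec-10-en-2-olate (not isolated) | CCCCCC/C=C\CCCCCCC[C@H](O[Li])C[Li] | intermediate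
11 | dichlorocerium derivative of 10, lithium alkoxide (not isolated) | CCCCCC/C=C\CCCCCCC[C@H](O[Li])C[Ce](Cl)Cl | intermediate
12 | (1R,4R,5S)-1-[(2S,10Z)-2-hydroxyheptadec-10-en-1-yl]-4,5-(isopropylidenedioxy)cyclohex-2-en-1-ol | CCCCCC/C=C\CCCCCCC[C@H](O)C[C@]1(O)C=C[C@H]2OC(C)(C)O[C@H]2C1 | intermediate
13 | (1R,4R,5S)-1-[(2S,10Z)-2-hydroxyheptadec-10-en-1-yl]cyclohex-2-ene-1,4,5-triol | CCCCCC/C=C\CCCCCCC[C@H](O)C[C@]1(O)C=C[C@@H](O)[C@@H](O)C1 | target

## Step count and risks

Total steps: 8. Longest linear sequence: 6 (steps 1, 2, 3, 4, 7, 8 from benzene).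

Step 3 is the riskiest, because the regiochemistry and enantiotopos selectivity of the hydroboration are untested on this diene. The fallback moves the symmetry-breaking to an epoxide and sets out from benzene 1. Birch reduction (Li, NH3, t-BuOH) gives cyclohexa-1,4-diene F1. Mono-dihydroxylation (cat. OsO4, NMO) gives meso cis-cyclohex-4-ene-1,2-diol F2. Acetonide formation gives the meso tetrahydrobenzodioxole F3, and mCPBA epoxidation anti to the dioxolane gives the meso epoxide F4. Enantioselective β-deprotonation of F4 with a chiral lithium amide (catalytic, with LDA/DBU) opens the oxirane to the allylic alcohol, and the route is rejoined at 5.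

Step 7 is next, because the β-lithioalkoxide may decompose or act as a base towards the elimination-prone enone. The fallback uses a stabilised carbanion and sets out from 9. Opening with sodium benzenesulfinate gives (2S,10Z)-1-(phenylsulfonyl)heptadec-10-en-2-ol F5. Two equivalents of n-BuLi give its O,C-dilithio derivative F6 (not isolated), which adds 1,2 to 6 anti to the dioxolane to give the sulfonyl diol F7 (epimers at the sulfonyl carbon). Reductive desulfonylation (Na/Hg, Na2HPO4, MeOH) then comes back to the route at 12.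

Step 8 is third, because acid could ionise the tertiary allylic alcohol and lead to transposition or aromatisation. The fallback replaces the acetal by a fluoride-labile group and sets out from 2. TIPDSCl2/imidazole gives the cis-5,6-(tetraisopropyldisiloxanediyldioxy)cyclohexa-1,3-diene F8. Steps 3, 4 and 7 are then run as written, through the allylborane F9 (not isolated), the allylic alcohol F10, the enone F11 and the protected adduct F12 (from 11). TBAF/AcOH in THF finally removes the disiloxane under non-acidic conditions and arrives at 13.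

## Further compounds

F1 | step 3 | cyclohexa-1,4-diene | C1C=CCC=C1
F2 | step 3 | meso cis-cyclohex-4-ene-1,2-diol | C1=CC[C@@H](O)[C@@H](O)C1
F3 | step 3 | (3aR,7aS)-2,2-dimethyl-3a,4,7,7a-tetrahydro-1,3-benzodioxole (meso) | C1=CC[C@H]2OC(C)(C)O[C@H]2C1
F4 | step 3 | meso 4,5-(isopropylidenedioxy)cyclohexene oxide, oxirane trans to the dioxolane | C1[C@@H]2O[C@@H]2C[C@H]3OC(C)(C)O[C@H]31
F5 | step 7 | (2S,10Z)-1-(phenylsulfonyl)heptadec-10-en-2-ol | CCCCCC/C=C\CCCCCCC[C@H](O)CS(=O)(=O)c1ccccc1
F6 | step 7 | O,C-dilithio derivative of F5 (not isolated) | CCCCCC/C=C\CCCCCCC[C@H](O[Li])C([Li])S(=O)(=O)c1ccccc1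
F7 | step 7 | (1R,4R,5S)-1-[(2S,10Z)-2-hydroxy-1-(phenylsulfonyl)heptadec-10-en-1-yl]-4,5-(isopropylidenedioxy)cyclohex-2-en-1-ol, epimers at C1' | CCCCCC/C=C\CCCCCCC[C@H](O)C(S(=O)(=O)c1ccccc1)[C@]1(O)C=C[C@H]2OC(C)(C)O[C@H]2C1
F8 | step 8 | cis-5,6-(1,1,3,3-tetraisopropyldisiloxane-1,3-diyldioxy)cyclohexa-1,3-diene (meso) | C1=C[C@H]2O[Si](C(C)C)(C(C)C)O[Si](C(C)C)(C(C)C)O[C@H]2C=C1
F9 | step 8 | TIPDS analogue of allylborane 4 (not isolated) | B([C@@H]1C=C[C@H]2O[Si](C(C)C)(C(C)C)O[Si](C(C)C)(C(C)C)O[C@H]2C1)([C@@H]1C[C@@H]2C[C@H]([C@H]1C)C2(C)C)[C@@H]1C[C@@H]2C[C@H]([C@H]1C)C2(C)C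
F10 | step 8 | TIPDS analogue of allylic alcohol 5 | O[C@@H]1C=C[C@H]2O[Si](C(C)C)(C(C)C)O[Si](C(C)C)(C(C)C)O[C@H]2C1
F11 | step 8 | TIPDS analogue of enone 6 | O=C1C=C[C@H]2O[Si](C(C)C)(C(C)C)O[Si](C(C)C)(C(C)C)O[C@H]2C1
F12 | step 8 | TIPDS analogue of adduct 12 | CCCCCC/C=C\CCCCCCC[C@H](O)C[C@]1(O)C=C[C@H]2O[Si](C(C)C)(C(C)C)O[Si](C(C)C)(C(C)C)O[C@H]2C1
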